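**Retrosynthetic overview**
1. Target ⇒ bicyclic hemiketal: the endo 4-hydroxy-3-methoxyphenyl centre (C1) is made last, by hydride delivery to the convex face of a cyclic aryl oxocarbenium ion; hemiketal ⇒ exo-aryl bicyclic γ-lactone + C,O-dilithiated 4-bromo-2-methoxyphenol.
2. Bicyclic lactone ⇒ acyclic α-bromo-β-alkoxy ester: one flask closes ring A (the aryl-bearing oxolane, 5-exo radical C–C closure) and then ring B (the γ-lactone, O-alkylation of the ester by the transferred bromide).
3. α-Bromo ester ⇒ (R)-1-arylallyl alcohol + methyl 2-bromoacrylate (oxa-Michael); this carbinol is the only stereocentre brought in and it relays to the other three.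
4. (R)-Allyl alcohol ⇒ O-prenylvanillin (catalytic asymmetric vinylation) ⇒ vanillin + prenyl bromide; the prenyl ether is carried from the first step, so the two phenols never have to be differentiated.
5. Ring order: A, then B, in the same operation; ring B is not reopened, its carbonyl carbon becomes the ArCH–O carbon.

Assumption: the SMILES is taken literally, i.e. the (1S,3aS,4R,6aS) isomer with the free-phenol aryl endo (concave face) and the prenyloxyaryl exo; below, Ar = 3-methoxy-4-[(3-methylbut-2-en-1-yl)oxy]phenyl.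

**Step 1**
Reactants: 1 vanillin (4-hydroxy-3-methoxybenzaldehyde); 2 1-bromo-3-methylbut-2-ene (prenyl bromide)
Product: 3 3-methoxy-4-[(3-methylbut-2-en-1-yl)oxy]benzaldehyde
Conditions: K2CO3 (1.5 equiv), DMF, rt, 12 h
Reagents that add atoms: none
Why: Williamson ether synthesis, in which the phenoxide of 1 displaces bromide from the primary allylic bromide 2 (SN2) so that the prenyl ether is in place from the start; no stereocentre is formed.

**Step 2**
Reactants: 3 3-methoxy-4-[(3-methylbut-2-en-1-yl)oxy]benzaldehyde; 4 vinylmagnesium bromide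
Product: 6 (1R)-1-Ar-prop-2-en-1-ol, via divinylzinc 5 (not isolated)
Conditions: 4 (2.4 equiv), ZnCl2 (1.2 equiv), Et2O, 0 °C, then 1,4-dioxane, filter; (+)-MIB [(2R)-3-exo-morpholinoisoborneol, 5 mol %], 3, toluene, 0 °C; aq. NH4Cl
Reagents that add atoms: none
Why: Amino-alcohol-catalysed enantioselective organozinc addition to an aldehyde (Noyori/Oppolzer-type vinylzinc addition), in which (+)-MIB, the enantiomer of the ligand that gives (S)-carbinols, is expected to deliver a vinyl group to the Re face of 3 and so set the (R)-carbinol centre that later controls all the others, the aryl prenyl ether being inert to organozinc reagents.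

**Step 3**
Reactants: 6 (1R)-1-Ar-prop-2-en-1-ol; 7 methyl 2-bromoprop-2-enoate (methyl 2-bromoacrylate)
Product: 8 methyl (2RS)-2-bromo-3-{[(1R)-1-Ar-prop-2-en-1-yl]oxy}propanoate
Conditions: 7 (1.5 equiv), KOt-Bu (10 mol %), THF, −20 °C; AcOH (10 mol %)
Reagents that add atoms: none
Why: Base-catalysed oxa-Michael (conjugate) addition, in which the alkoxide of 6 adds to the β-carbon of the α-bromoacrylate and the α-bromo enolate is protonated by further 6 so that base never accumulates; the carbinol centre is untouched and the new C–Br centre (both epimers) is irrelevant because it becomes a planar radical in step 4.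

**Step 4**
Reactants: 8 methyl (2RS)-2-bromo-3-{[(1R)-1-Ar-prop-2-en-1-yl]oxy}propanoate
Product: 10 (3aS,4R,6aS)-4-Ar-tetrahydro-1H,3H-furo[3,4-c]furan-1-one, via bromomethyl oxolane ester 9 (not isolated)
Conditions: CuBr (10 mol %), TPMA [tris(2-pyridylmethyl)amine, 10 mol %], degassed MeCN (0.03 M), 60 °C; then air, Bu4NI (20 mol %), 80 °C
Reagents that add atoms: none
Why: Copper-catalysed atom-transfer radical cyclisation (Kharasch-type, 5-exo-trig) followed by iodide-assisted dealkylative lactonisation, in which the α-ester radical closes ring A through a Beckwith–Houk chair transition state with the aryl group pseudo-equatorial (aryl trans to the new CH2Br; the ester-cis epimer, the usual preference for a substituent on the radical carbon, is the one that goes on), bromine transfer gives 9, and on heating the ester carbonyl oxygen displaces the primary halide to close ring B as the only possible cis-fused γ-lactone, so that C3a and C6a are both set from the carbinol centre.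

**Step 5**
Reactants: 10 (3aS,4R,6aS)-4-Ar-tetrahydro-1H,3H-furo[3,4-c]furan-1-one; 11 4-bromo-2-methoxyphenol
Product: 13 (3aS,4R,6aS)-1-(4-hydroxy-3-methoxyphenyl)-4-Ar-tetrahydro-1H,3H-furo[3,4-c]furan-1-ol, via lithium 4-lithio-2-methoxyphenolate 12 (not isolated)
Conditions: 11 (1.5 equiv), t-BuLi (4.5 equiv), THF, −78 → −40 °C; then 10, −78 °C; AcOH, −78 °C
Reagents that add atoms: none
Why: Halogen–lithium exchange followed by 1,2-addition of an aryllithium to a lactone (C-aryl-glycoside-type lactol synthesis), in which the first equivalent of t-BuLi forms the lithium phenoxide and two more effect Br–Li exchange, the C-lithio phenoxide adds once to the lactone carbonyl because the para-phenoxide-substituted lactolate/ketone is strongly deactivated towards a second addition, the three stereocentres of 10 are untouched and the new hemiketal centre (both epimers, in ring–chain equilibrium with the open hydroxy ketone) is erased again in step 6.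

**Step 6**
Reactants: 13 (3aS,4R,6aS)-1-(4-hydroxy-3-methoxyphenyl)-4-Ar-tetrahydro-1H,3H-furo[3,4-c]furan-1-ol
Product: 15 4-[(1S,3aS,4R,6aS)-4-Ar-tetrahydro-1H,3H-furo[3,4-c]furan-1-yl]-2-methoxyphenol, via bicyclic oxocarbenium ion 14 (not isolated)
Conditions: Et3SiH (3 equiv), BF3·OEt2 (1.5 equiv), CH2Cl2, −78 °C, 45 min; Et3N, −78 °C
Reagents that add atoms: none
Why: Lewis-acid-mediated ionic hydrogenation of a lactol (Kishi-type hemiketal reduction), in which BF3 ionises 13 to the planar aryl-stabilised oxocarbenium ion 14 and Et3SiH delivers hydride to its convex face (the face of the two bridgehead hydrogens), placing the new hydrogen exo and the 4-hydroxy-3-methoxyphenyl group endo, i.e. (1S), while the low temperature spares the prenyl ether and the exo benzylic ether.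

**Compound list**
1 | vanillin (4-hydroxy-3-methoxybenzaldehyde) | COc1cc(C=O)ccc1O | starting material
2 | 1-bromo-3-methylbut-2-ene (prenyl bromide) | CC(C)=CCBr | starting material
3 | 3-methoxy-4-[(3-methylbut-2-en-1-yl)oxy]benzaldehyde | COc1cc(C=O)ccc1OCC=C(C)C | intermediate
4 | vinylmagnesium bromide | C=C[Mg]Br | starting material
5 | divinylzinc | C=C[Zn]C=C | intermediate
6 | (1R)-1-{3-methoxy-4-[(3-methylbut-2-en-1-yl)oxy]phenyl}prop-2-en-1-ol | O[C@H](C=C)c1ccc(OCC=C(C)C)c(OC)c1 | intermediate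
7 | methyl 2-bromoprop-2-enoate | COC(=O)C(Br)=C | starting material
8 | methyl (2RS)-2-bromo-3-{[(1R)-1-{3-methoxy-4-[(3-methylbut-2-en-1-yl)oxy]phenyl}prop-2-en-1-yl]oxy}propanoate | COC(=O)C(Br)CO[C@H](C=C)c1ccc(OCC=C(C)C)c(OC)c1 | intermediate
9 | methyl (3S,4R,5R)-4-(bromomethyl)-5-{3-methoxy-4-[(3-methylbut-2-en-1-yl)oxy]phenyl}oxolane-3-carboxylate (aryl trans, ester cis to CH2Br) | COC(=O)[C@@H]1CO[C@@H](c2ccc(OCC=C(C)C)c(OC)c2)[C@@H]1CBr | intermediate
10 | (3aS,4R,6aS)-4-{3-methoxy-4-[(3-methylbut-2-en-1-yl)oxy]phenyl}tetrahydro-1H,3H-furo[3,4-c]furan-1-one (cis-fused, aryl exo) | O=C1OC[C@@H]2[C@H]1CO[C@H]2c1ccc(OCC=C(C)C)c(OC)c1 | intermediate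
11 | 4-bromo-2-methoxyphenol | COc1cc(Br)ccc1O | starting material
12 | lithium 4-lithio-2-methoxyphenolate | [Li]Oc1ccc([Li])cc1OC | intermediate
13 | (3aS,4R,6aS)-1-(4-hydroxy-3-methoxyphenyl)-4-{3-methoxy-4-[(3-methylbut-2-en-1-yl)oxy]phenyl}tetrahydro-1H,3H-furo[3,4-c]furan-1-ol (hemiketal, both C1 epimers) | COc1cc(C2(O)OC[C@@H]3[C@H]2CO[C@H]3c2ccc(OCC=C(C)C)c(OC)c2)ccc1O | intermediate
14 | (3aS,4R,6aS)-1-(4-hydroxy-3-methoxyphenyl)-4-{3-methoxy-4-[(3-methylbut-2-en-1-yl)oxy]phenyl}-3a,4,6,6a-tetrahydro-3H-furo[3,4-c]furan-2-ium (C1=O2 oxocarbenium ion) | COc1cc(C2=[O+]C[C@@H]3[C@H]2CO[C@H]3c2ccc(OCC=C(C)C)c(OC)c2)ccc1O | intermediate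
15 | 4-[(1S,3aS,4R,6aS)-4-{3-methoxy-4-[(3-methylbut-2-en-1-yl)oxy]phenyl}tetrahydro-1H,3H-furo[3,4-c]furan-1-yl]-2-methoxyphenol | COc1cc([C@H]2OC[C@@H]3[C@H]2CO[C@H]3c2ccc(OCC=C(C)C)c(OC)c2)ccc1O | target

**Step count and risks**
Total steps: 6. Longest linear sequence: 6 (1 → 3 → 6 → 8 → 10 → 13 → 15); compounds 2, 4, 7 and 11 are bought.

Step 3 is the first weak point. A secondary alkoxide and methyl 2-bromoacrylate can give acrylate oligomers or cyclopropanes instead of the 1:1 adduct. The fallback sets out from alcohol 6: add it to methyl acrylate under PMe3 catalysis to give methyl 3-{[(1R)-1-Ar-prop-2-en-1-yl]oxy}propanoate F1. Then form the lithium enolate (LDA, THF, −78 °C) and brominate it with CBr4, which returns to the route at bromo ester 8.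

Step 4 is the most exposed step. Only the epimer of 9 with the ester cis to CH2Br can lactonise. The preference for that epimer may be weak for an ester-substituted radical, and base cannot be used to correct it because the γ-halo ester enolate closes to a cyclopropane. The fallback sets out from alcohol 6 and makes the radical carbon symmetric:
- Oxa-Michael addition to dimethyl methylidenemalonate (KOt-Bu cat., THF, −78 °C, slow addition) gives dimethyl 2-({[(1R)-1-Ar-prop-2-en-1-yl]oxy}methyl)propanedioate F2.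
- DBU/CBrCl3 converts it into dimethyl 2-bromo-2-({[(1R)-1-Ar-prop-2-en-1-yl]oxy}methyl)propanedioate F3.
- Visible-light atom-transfer cyclisation (Ru(bpy)3Cl2 1 mol %, LiBr, DMF, blue LEDs) gives dimethyl (4R,5R)-4-(bromomethyl)-5-Ar-oxolane-3,3-dicarboxylate F4, in which one ester is necessarily cis to CH2Br.
- Warming to 80 °C closes methyl (3aS,4R,6aS)-4-Ar-1-oxotetrahydro-1H,3H-furo[3,4-c]furan-6a(6H)-carboxylate F5.
- Krapcho dealkoxycarbonylation (LiCl, wet DMSO, 120 °C), with protonation giving the only possible cis ring fusion, comes back to the route at lactone 10.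

Step 5 depends on the unprotected dianion 12. It may form sluggishly, be poorly soluble, or enolise the lactone. The fallback sets out from phenol 11 and lactone 10:
- Silylate 11 (TBSCl, imidazole, DMF) to (4-bromo-2-methoxyphenoxy)(tert-butyl)dimethylsilane F6.
- Exchange with n-BuLi (THF, −78 °C) to {4-[(tert-butyldimethylsilyl)oxy]-3-methoxyphenyl}lithium F7.
- Add it to 10 to give the silyl-protected hemiketal (3aS,4R,6aS)-1-{4-[(tert-butyldimethylsilyl)oxy]-3-methoxyphenyl}-4-Ar-tetrahydro-1H,3H-furo[3,4-c]furan-1-ol F8.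
- Reduce with Et3SiH/BF3·OEt2 at −78 °C to tert-butyl{4-[(1S,3aS,4R,6aS)-4-Ar-tetrahydro-1H,3H-furo[3,4-c]furan-1-yl]-2-methoxyphenoxy}dimethylsilane F9.
- Desilylate (TBAF, THF, 0 °C), which comes back to the route at target 15.

**Further compounds**
F1 | step 3 | methyl 3-{[(1R)-1-{3-methoxy-4-[(3-methylbut-2-en-1-yl)oxy]phenyl}prop-2-en-1-yl]oxy}propanoate | COC(=O)CCO[C@H](C=C)c1ccc(OCC=C(C)C)c(OC)c1
F2 | step 4 | dimethyl 2-({[(1R)-1-{3-methoxy-4-[(3-methylbut-2-en-1-yl)oxy]phenyl}prop-2-en-1-yl]oxy}methyl)propanedioate | COC(=O)C(CO[C@H](C=C)c1ccc(OCC=C(C)C)c(OC)c1)C(=O)OC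
F3 | step 4 | dimethyl 2-bromo-2-({[(1R)-1-{3-methoxy-4-[(3-methylbut-2-en-1-yl)oxy]phenyl}prop-2-en-1-yl]oxy}methyl)propanedioate | COC(=O)C(Br)(CO[C@H](C=C)c1ccc(OCC=C(C)C)c(OC)c1)C(=O)OC
F4 | step 4 | dimethyl (4R,5R)-4-(bromomethyl)-5-{3-methoxy-4-[(3-methylbut-2-en-1-yl)oxy]phenyl}oxolane-3,3-dicarboxylate | COC(=O)C1(C(=O)OC)CO[C@@H](c2ccc(OCC=C(C)C)c(OC)c2)[C@@H]1CBr
F5 | step 4 | methyl (3aS,4R,6aS)-4-{3-methoxy-4-[(3-methylbut-2-en-1-yl)oxy]phenyl}-1-oxotetrahydro-1H,3H-furo[3,4-c]furan-6a(6H)-carboxylate | O=C1OC[C@@H]2[C@@]1(C(=O)OC)CO[C@H]2c1ccc(OCC=C(C)C)c(OC)c1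
F6 | step 5 | (4-bromo-2-methoxyphenoxy)(tert-butyl)dimethylsilane | COc1cc(Br)ccc1O[Si](C)(C)C(C)(C)C
F7 | step 5 | {4-[(tert-butyldimethylsilyl)oxy]-3-methoxyphenyl}lithium | [Li]c1ccc(O[Si](C)(C)C(C)(C)C)c(OC)c1
F8 | step 5 | (3aS,4R,6aS)-1-{4-[(tert-butyldimethylsilyl)oxy]-3-methoxyphenyl}-4-{3-methoxy-4-[(3-methylbut-2-en-1-yl)oxy]phenyl}tetrahydro-1H,3H-furo[3,4-c]furan-1-ol | COc1cc(C2(O)OC[C@@H]3[C@H]2CO[C@H]3c2ccc(OCC=C(C)C)c(OC)c2)ccc1O[Si](C)(C)C(C)(C)C
F9 | step 5 | tert-butyl{4-[(1S,3aS,4R,6aS)-4-{3-methoxy-4-[(3-methylbut-2-en-1-yl)oxy]phenyl}tetrahydro-1H,3H-furo[3,4-c]furan-1-yl]-2-methoxyphenoxy}dimethylsilane | COc1cc([C@H]2OC[C@@H]3[C@H]2CO[C@H]3c2ccc(OCC=C(C)C)c(OC)c2)ccc1O[Si](C)(C)C(C)(C)C
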